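Ring A of the target (C4a, C5, C6, C7, C8, C8a) carries adjacent methoxy groups on C6 and C7 and shares the C4a=C8a alkene with the pyranone ring. At the 5,8-dihydro level it is therefore cut at C4a–C5 and C8–C8a into 2,3-dimethoxybuta-1,3-diene and a 4-pyranone with a phenylsulfinyl group on C4a as a traceless activator.
The pyranone is cut at C2–C3 and O1–C8a into 3-[4-(benzyloxy)-3-methoxyphenyl]propanoyl chloride and the dimethylaminomethylene derivative of (phenylthio)acetone, so sulfur is in place from the start.
Forward order: pyranone ring (enolate C-acylation, acid ring closure), sulfide to sulfoxide, ring A by [4+2] cycloaddition with loss of benzenesulfenic acid, DDQ aromatization, hydrogenolysis of the benzyl ether.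
Stereochemistry: the target has no stereocenter; the sulfur stereocenter and the two ring-fusion carbons of the cycloadduct are transient and are erased by the elimination.

Key step: step 6

Assumption: the push–pull alkene of 5 and 6 is drawn Z (dimethylamino group anti to the ketone), as is usual for such amino enones; the geometry is lost in step 4 and has no bearing on the route.

Step 1
Reactants: 1 3-(4-hydroxy-3-methoxyphenyl)propanoic acid (dihydroferulic acid)
Product: 2 3-[4-(benzyloxy)-3-methoxyphenyl]propanoic acid
Conditions: BnBr (1.3 equiv), NaOH (3 equiv), EtOH–H2O, reflux; then HCl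
Reagents that add atoms: benzyl bromide, BrCc1ccccc1
Why: Williamson ether synthesis: in aqueous ethanol the phenoxide is far more nucleophilic than the carboxylate and any benzyl ester is saponified by the excess NaOH, so the acid with a benzyl-protected phenol should form directly; the benzyl ether withstands steps 2 to 7 and leaves by hydrogenolysis at the end.

Step 2
Reactants: 2 3-[4-(benzyloxy)-3-methoxyphenyl]propanoic acid
Product: 3 3-[4-(benzyloxy)-3-methoxyphenyl]propanoyl chloride
Conditions: (COCl)2 (1.3 equiv), DMF (cat.), CH2Cl2, 0 °C to rt; evaporated, used crude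
Reagents that add atoms: oxalyl chloride, ClC(=O)C(Cl)=O
Why: Acid chloride formation with oxalyl chloride, catalysed by the chloroiminium salt from DMF, gives only gaseous by-products and should leave the aryl benzyl and methyl ethers untouched at room temperature.

Step 3
Reactants: 4 1-(phenylsulfanyl)propan-2-one ((phenylthio)acetone)
Product: 5 (Z)-4-(dimethylamino)-3-(phenylsulfanyl)but-3-en-2-one
Conditions: Me2NCH(OMe)2 (1.3 equiv), toluene, 90 °C
Reagents that add atoms: N,N-dimethylformamide dimethyl acetal, COC(OC)N(C)C
Why: Condensation of an active methylene group with an amide acetal: the CH2 between carbonyl and sulfur is far more acidic than the methyl group, so the dimethylaminomethylene unit should enter there alone and leave the acetyl CH3 as the only enolizable site for step 4.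

Step 4
Reactants: 5 (Z)-4-(dimethylamino)-3-(phenylsulfanyl)but-3-en-2-one; 3 3-[4-(benzyloxy)-3-methoxyphenyl]propanoyl chloride
Product: 7 2-{2-[4-(benzyloxy)-3-methoxyphenyl]ethyl}-5-(phenylsulfanyl)-4H-pyran-4-one, via diketone 6 (not isolated)
Conditions: 5 (2.1 equiv), LiN(SiMe3)2 (2.1 equiv), THF, −78 °C; 3 (1.0 equiv), −78 to −40 °C; AcOH quench; then CF3CO2H, CH2Cl2, rt
Reagents that add atoms: none
Why: Crossed Claisen-type C-acylation of the kinetic lithium enolate of a β-amino enone by an acid chloride (the second equivalent of enolate takes up the acidic proton of 6), followed by acid-mediated attack of the enol oxygen on the aminomethylene carbon and loss of dimethylamine, is the established two-stage assembly of 2-substituted 4-pyranones and places sulfur next to the carbonyl without a separate C–S bond formation.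

Step 5
Reactants: 7 2-{2-[4-(benzyloxy)-3-methoxyphenyl]ethyl}-5-(phenylsulfanyl)-4H-pyran-4-one
Product: 8 2-{2-[4-(benzyloxy)-3-methoxyphenyl]ethyl}-5-(phenylsulfinyl)-4H-pyran-4-one (racemic at sulfur)
Conditions: mCPBA (1.0 equiv), CH2Cl2, −78 to −20 °C
Reagents that add atoms: 3-chloroperoxybenzoic acid (mCPBA), OOC(=O)c1cccc(Cl)c1
Why: Electrophilic oxygen transfer from the peracid to sulfur, the most nucleophilic site of 7, should stop at the sulfoxide with one equivalent at low temperature; the sulfur stereocenter forms without control as a racemate, which is immaterial because step 6 removes it.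

Step 6
Reactants: 8 2-{2-[4-(benzyloxy)-3-methoxyphenyl]ethyl}-5-(phenylsulfinyl)-4H-pyran-4-one; 9 2,3-dimethoxybuta-1,3-diene
Product: 11 2-{2-[4-(benzyloxy)-3-methoxyphenyl]ethyl}-6,7-dimethoxy-5,8-dihydro-4H-chromen-4-one, via sulfinyl cycloadduct 10 (not isolated)
Conditions: 9 (5 equiv), 2,6-lutidine (0.2 equiv), BHT (cat.), toluene, sealed tube, 130 °C; filtration through Et3N-washed silica
Reagents that add atoms: none
Why: Proposed new method: the sulfinyl-bearing C5=C6 alkene of 8 (C4a=C8a in chromone numbering) is polarized by the C4 carbonyl and the sulfinyl group on the same carbon and should act as the 2π partner toward the electron-rich diene 9 in a normal-electron-demand Diels–Alder reaction, the closest known reaction type being the cycloaddition of α-sulfinyl enones, sulfinyl quinones and 3-acceptor-substituted chromones followed by sulfoxide pyrolysis. Ring A closes by a concerted suprafacial [4+2] cycloaddition that forms C4a–C5 and C8–C8a in one event and gives the cis-fused adduct 10. In 10 the sulfinyl group on C4a and the hydrogen on C8a are syn, so thermal syn-elimination through a five-membered transition state expels benzenesulfenic acid, restores the C4a=C8a alkene of the pyranone and makes the sequence irreversible. The two ring-fusion stereocenters and the sulfur stereocenter of 10 are destroyed in this elimination, so no stereocontrol is required. The selectivity needed is the choice between the two pyranone alkenes, which the sulfinyl group settles in favour of the alkene that carries it (the other is only a donor-substituted vinylogous ester), and the symmetrical diene leaves no regiochemical choice for the methoxy groups. Should elimination run partly toward C5–H, the 8,8a-dihydro isomer formed would be carried to the same arene in step 7.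

Step 7
Reactants: 11 2-{2-[4-(benzyloxy)-3-methoxyphenyl]ethyl}-6,7-dimethoxy-5,8-dihydro-4H-chromen-4-one
Product: 12 2-{2-[4-(benzyloxy)-3-methoxyphenyl]ethyl}-6,7-dimethoxy-4H-chromen-4-one
Conditions: DDQ (1.05 equiv), CH2Cl2, 0 °C; NaHCO3 wash
Reagents that add atoms: none
Why: DDQ dehydrogenation of a 1,4-cyclohexadiene (hydride abstraction from the doubly allylic C5 or C8, then proton loss) is driven by aromatization of ring A and, at 0 °C with one equivalent, should be far faster than any attack on the unactivated benzyl ether or the ArCH2CH2 linker.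

Step 8
Reactants: 12 2-{2-[4-(benzyloxy)-3-methoxyphenyl]ethyl}-6,7-dimethoxy-4H-chromen-4-one
Product: 13 2-[2-(4-hydroxy-3-methoxyphenyl)ethyl]-6,7-dimethoxy-4H-chromen-4-one (target)
Conditions: H2 (1 atm), 10% Pd/C, EtOAc–EtOH, rt
Reagents that add atoms: none
Why: Catalytic hydrogenolysis of a benzyl aryl ether; at 1 atm and room temperature the C2=C3 alkene of the chromone and the aryl methyl ethers should survive if uptake is stopped after one equivalent, and 12 is freed of sulfur residues by chromatography beforehand so that the catalyst is not poisoned.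

Compound list
1 | 3-(4-hydroxy-3-methoxyphenyl)propanoic acid | COc1cc(CCC(=O)O)ccc1O | starting material
2 | 3-[4-(benzyloxy)-3-methoxyphenyl]propanoic acid | COc1cc(CCC(=O)O)ccc1OCc1ccccc1 | intermediate
3 | 3-[4-(benzyloxy)-3-methoxyphenyl]propanoyl chloride | COc1cc(CCC(Cl)=O)ccc1OCc1ccccc1 | intermediate
4 | 1-(phenylsulfanyl)propan-2-one | CC(=O)CSc1ccccc1 | starting material
5 | (Z)-4-(dimethylamino)-3-(phenylsulfanyl)but-3-en-2-one | CN(C)/C=C(\Sc1ccccc1)C(C)=O | intermediate
6 | (Z)-7-[4-(benzyloxy)-3-methoxyphenyl]-1-(dimethylamino)-2-(phenylsulfanyl)hept-1-ene-3,5-dione (not isolated) | CN(C)/C=C(\Sc1ccccc1)C(=O)CC(=O)CCc1ccc(OCc2ccccc2)c(OC)c1 | intermediate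
7 | 2-{2-[4-(benzyloxy)-3-methoxyphenyl]ethyl}-5-(phenylsulfanyl)-4H-pyran-4-one | O=c1cc(CCc2ccc(OCc3ccccc3)c(OC)c2)occ1Sc1ccccc1 | intermediate
8 | 2-{2-[4-(benzyloxy)-3-methoxyphenyl]ethyl}-5-(phenylsulfinyl)-4H-pyran-4-one, racemic at sulfur | O=S(c1ccccc1)c1coc(CCc2ccc(OCc3ccccc3)c(OC)c2)cc1=O | intermediate
9 | 2,3-dimethoxybuta-1,3-diene | C=C(OC)C(OC)=C | starting material
10 | cis-fused 2-{2-[4-(benzyloxy)-3-methoxyphenyl]ethyl}-6,7-dimethoxy-4a-(phenylsulfinyl)-4a,5,8,8a-tetrahydro-4H-chromen-4-one, racemic, sulfinyl group on C4a syn to H on C8a, both sulfur epimers (not isolated) | O=C1C=C(CCc3ccc(OCc4ccccc4)c(OC)c3)O[C@@H]2CC(OC)=C(OC)C[C@]12S(=O)c1ccccc1 | intermediate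
11 | 2-{2-[4-(benzyloxy)-3-methoxyphenyl]ethyl}-6,7-dimethoxy-5,8-dihydro-4H-chromen-4-one | COC1=C(OC)Cc2oc(CCc3ccc(OCc4ccccc4)c(OC)c3)cc(=O)c2C1 | intermediate
12 | 2-{2-[4-(benzyloxy)-3-methoxyphenyl]ethyl}-6,7-dimethoxy-4H-chromen-4-one | COc1cc(CCc2cc(=O)c3cc(OC)c(OC)cc3o2)ccc1OCc1ccccc1 | intermediate
13 | 2-[2-(4-hydroxy-3-methoxyphenyl)ethyl]-6,7-dimethoxy-4H-chromen-4-one | COc1cc(CCc2cc(=O)c3cc(OC)c(OC)cc3o2)ccc1O | target

Total steps: 8. Longest linear sequence: 7 steps (steps 1, 2, 4, 5, 6, 7, 8, from 1 to 13).

Steps most likely to fail

Step 6. Donation from the ring oxygen into the dienophile alkene may make the cycloaddition so slow that polymerization of the diene, or acid-promoted hydrolysis of its enol ethers, overtakes ring formation. Chelating activation with ZnBr2 or high pressure would be tried before the approach is changed. The fallback uses known chemistry, sets out from 3 and returns at 12. Acylation of commercial 1-(2-hydroxy-4,5-dimethoxyphenyl)ethan-1-one (CC(=O)c1cc(OC)c(OC)cc1O) with 3 in pyridine–CH2Cl2 should give the aryl ester 2-acetyl-4,5-dimethoxyphenyl 3-[4-(benzyloxy)-3-methoxyphenyl]propanoate F1. Baker–Venkataraman rearrangement with KO-t-Bu in THF should give the diketone 5-[4-(benzyloxy)-3-methoxyphenyl]-1-(2-hydroxy-4,5-dimethoxyphenyl)pentane-1,3-dione F2. Cyclodehydration with p-TsOH in toluene at reflux should give chromone 12, after which step 8 follows. Ring A is then bought as an arene and not built.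

Step 4. O-acylation of the enolate, dehydrochlorination of the acid chloride to a ketene, or quenching of the enolate by the more acidic diketone may leave conversion low. The fallback sets out from 3 (with 5) and returns at 7 through 6. Reduction of 3 with LiAlH(O-t-Bu)3 in THF at −78 °C should give 3-[4-(benzyloxy)-3-methoxyphenyl]propanal F3. Aldol addition of the lithium enolate of 5 (LiN(SiMe3)2, THF, −78 °C) should give the racemic β-hydroxy ketone (Z)-7-[4-(benzyloxy)-3-methoxyphenyl]-1-(dimethylamino)-5-hydroxy-2-(phenylsulfanyl)hept-1-en-3-one F4. Dess–Martin oxidation (NaHCO3-buffered, CH2Cl2) should give diketone 6, which is cyclized with CF3CO2H as in step 4 to 7.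

Step 7. The acidic hydroquinone by-product may hydrolyse the bis-enol ether before dehydrogenation is complete, or oxidation may spread to the electron-rich benzylic positions. The fallback sets out from 11 and returns at the target 13. Heating 11 with Pd/C in ethanol under argon should let the cyclohexadiene ring act as the hydrogen donor in a catalytic transfer hydrogenolysis, so that aromatization of ring A and loss of the benzyl group occur in one redox-neutral operation. Any 12 left over would be cleaved by admitting H2 as in step 8. No new compound is made.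

Further compounds
F1 | step 6 | 2-acetyl-4,5-dimethoxyphenyl 3-[4-(benzyloxy)-3-methoxyphenyl]propanoate | COc1cc(CCC(=O)Oc2cc(OC)c(OC)cc2C(C)=O)ccc1OCc1ccccc1
F2 | step 6 | 5-[4-(benzyloxy)-3-methoxyphenyl]-1-(2-hydroxy-4,5-dimethoxyphenyl)pentane-1,3-dione | COc1cc(CCC(=O)CC(=O)c2cc(OC)c(OC)cc2O)ccc1OCc1ccccc1
F3 | step 4 | 3-[4-(benzyloxy)-3-methoxyphenyl]propanal | COc1cc(CCC=O)ccc1OCc1ccccc1
F4 | step 4 | (Z)-7-[4-(benzyloxy)-3-methoxyphenyl]-1-(dimethylamino)-5-hydroxy-2-(phenylsulfanyl)hept-1-en-3-one, racemic | CN(C)/C=C(\Sc1ccccc1)C(=O)CC(O)CCc1ccc(OCc2ccccc2)c(OC)c1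
F0 | step 7 | none | none
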